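**Plan**
- Enabling feature: ring A is a methylated cyclohexane-1,3,5-trione whose C1 and C5 carbonyls both hang on spiro C6. A C6 gem-diacyl unit and the C2–C3–C4 unit of 3-pentanone can therefore close it, with the two acyl groups playing the same role.
- Cuts, in retrosynthetic order: C4–CH3 and O3–CH3; C1–C2 and C4–C5 (ring A); C6–C7 (cyclopentane); C9–C10; C6=C10, back to nopinone and β-pinene.
- Forward: the pinane is bought; quaternary C10 by conjugate addition; cyclopentane by oxidative radical 5-exo closure; ring A by double C-acylation; then O- and C-methylation.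
- Stereochemistry: C13/C15 from (1R,5R)-β-pinene; C10 by addition anti to the CMe2 bridge; C7 in the radical closure; C6 last, by methylating the C4 flank remote from isopropyl.
- Locants: ring A C1(=O)–C2(Me)=C3(OMe)–C4(Me)2–C5(=O)–C6; cyclopentane C6–C7(iPr)–C8–C9–C10; pinane ring C10–C11–C12–C13–C14–C15, with C16 the CMe2 bridge between C13 and C15.

Key step: step 8

Remark: trione 14 and its methyl ether 15 are each drawn as one tautomer. Proton transfer between O1 and O5 is fast, so the two flanks of ring A are equivalent and C6 is written without configuration until step 10.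

Step 1
Reactants: 1 (1R,5R)-(+)-β-pinene
Product: 2 (1S,5R)-(−)-nopinone
Conditions: O3, CH2Cl2–MeOH, −78 °C; then Me2S, −78 °C → rt
Reagents that add atoms: ozone, [O-][O+]=O
Why: Ozonolysis with reductive work-up cleaves only the exocyclic C=CH2 bond and leaves the bridgehead stereocentres C13 and C15 untouched.

Step 2
Reactants: 2 (1S,5R)-(−)-nopinone; 3 dibenzyl malonate
Product: 4 dibenzyl nopinylidenemalonate
Conditions: TiCl4 (2 equiv), pyridine (4 equiv), THF, 0 °C → rt
Reagents that add atoms: none
Why: Knoevenagel condensation under TiCl4–pyridine, in which TiCl4 activates the hindered ketone and forms the titanium malonate enolate, loss of the titanium-bound oxygen makes the condensation irreversible, and the cold buffered medium should spare the cyclobutane.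

Step 3
Reactants: 4 dibenzyl nopinylidenemalonate; 5 5-bromo-2-methylpent-2-ene
Product: 7 dibenzyl 2-[6,6-dimethyl-2-(4-methylpent-3-en-1-yl)bicyclo[3.1.1]heptan-2-yl]malonate, via homoprenylmagnesium bromide 6 (not isolated)
Conditions: 5, Mg, THF, rt; then 4, CuBr·SMe2 (10 mol%), THF, −40 → 0 °C; 1 M HCl
Reagents that add atoms: none
Why: Copper-catalysed conjugate addition of a Grignard reagent to an alkylidene malonate builds quaternary C10; the nucleophile should enter from the face opposite the CMe2 bridge (the exposed face of 2-methylene-pinanes), which places C9 anti and the malonyl carbon C6 syn to C16.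

Step 4
Reactants: 7 homoprenyl malonate
Product: 8 dibenzyl 6,6-dimethyl-3'-(prop-1-en-2-yl)spiro[bicyclo[3.1.1]heptane-2,1'-cyclopentane]-2',2'-dicarboxylate
Conditions: Mn(OAc)3·2H2O (2.2 equiv), Cu(OAc)2·H2O (1 equiv), AcOH, 60 °C
Reagents that add atoms: none
Why: Manganese triacetate oxidative free-radical cyclisation, in which the manganese enolate gives the C6 malonyl radical, this closes 5-exo-trig onto C7, and divalent copper (regenerated by trivalent manganese) oxidises the tertiary radical to the isopropenyl group; C7 should be set in a chair-like transition state with the dimethylvinyl terminus and the bulkier bridgehead branch C15 both pseudo-equatorial, so the new substituent ends up cis to C11 and trans to C15.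

Step 5
Reactants: 8 isopropenyl spiro dibenzyl ester
Product: 9 6,6-dimethyl-3'-isopropylspiro[bicyclo[3.1.1]heptane-2,1'-cyclopentane]-2',2'-dicarboxylic acid
Conditions: H2 (1 atm), Pd/C (10 wt%), EtOAc–EtOH, rt
Reagents that add atoms: none
Why: Heterogeneous hydrogenation removes both benzyl esters by hydrogenolysis and saturates the 1,1-disubstituted alkene in one operation; hydrogen adds across the exocyclic C=CH2, so C7 keeps its configuration.

Step 6
Reactants: 9 spiro gem-diacid
Product: 10 6,6-dimethyl-3'-isopropylspiro[bicyclo[3.1.1]heptane-2,1'-cyclopentane]-2',2'-dicarbonyl dichloride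
Conditions: (COCl)2 (3 equiv), DMF (cat.), CH2Cl2, 0 °C → rt
Reagents that add atoms: oxalyl chloride, O=C(Cl)C(=O)Cl
Why: Acid chloride formation through the Vilsmeier intermediate; C6 carries no hydrogen, so no ketene can form, and the gem-diacid is never heated, so it should not decarboxylate.

Step 7
Reactants: 11 3-pentanone
Product: 12 (Z)-3-(trimethylsilyloxy)pent-2-ene
Conditions: TMSOTf (1.1 equiv), Et3N (1.3 equiv), CH2Cl2, 0 °C; distillation
Reagents that add atoms: trimethylsilyl trifluoromethanesulfonate, C[Si](C)(C)OS(=O)(=O)C(F)(F)F
Why: Soft enolisation and O-silylation of a symmetrical ketone gives a single regioisomeric enol silane whose alkene geometry is immaterial.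

Step 8
Reactants: 10 spiro gem-diacid chloride; 12 (Z)-3-(trimethylsilyloxy)pent-2-ene
Product: 14 symmetric spiro trione (dienol form), via diketone acid chloride 13 (not isolated)
Conditions: TiCl4 (2.2 equiv), CH2Cl2, −78 °C, slow addition of 12 (1.0 equiv), → 0 °C; then iPr2NEt (3 equiv), 0 °C → rt; 1 M HCl
Reagents that add atoms: none
Why: TiCl4 activates one acyl chloride of 10 for Mukaiyama-type C-acylation by C2 of the enol silane (C1–C2, Me3SiCl leaves) and holds the resulting β-diketone 13 as a titanium 1,3-diketonate; iPr2NEt then enolises this chelate toward C4, as in titanium-mediated Claisen condensations, and C4 attacks the second acyl chloride (C4–C5). The closest known reaction type is the Effenberger cyclisation of ketone enol ethers with malonyl dichlorides to cyclohexane-1,3,5-triones, run here on an acyclic ketone and a fully substituted malonyl dichloride. Ring A closes by a 6-(enolendo)-exo-trig acylation. No stereocentre is created: C2 and C4 end up enolised and the two acyl arms on C6 interconvert by tautomerism, so either acyl chloride may react first and both mono-adducts converge on 14. The selectivity needed is carbon over oxygen acylation in the closure: chelation of O1 and O3 to titanium lowers their nucleophilicity, any enol lactone can revert under the Lewis acid, and deprotonation of the strongly acidic trione should make the C-acylation irreversible.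

Step 9
Reactants: 14 symmetric spiro trione
Product: 15 3-O-methyl ether of the spiro trione
Conditions: HC(OMe)3 (3 equiv), MeOH, TsOH·H2O (cat.), rt
Reagents that add atoms: methanol, CO (solvent; also released from trimethyl orthoformate, COC(OC)OC)
Why: Acid-catalysed Fischer-type enol etherification by addition–elimination of methanol, with the orthoformate removing water; of the three ring carbonyl carbons only C3 is not attached to quaternary C6, so methanol should add there, as 1,3-diones with a neighbouring quaternary centre give the alkoxy enone at the unhindered carbonyl.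

Step 10
Reactants: 15 3-O-methyl ether of the spiro trione
Product: 16 CNP0307059.1
Conditions: NaOMe (1.2 equiv), MeI (5 equiv), MeOH, 0 °C → rt
Reagents that add atoms: iodomethane, CI
Why: C-alkylation of the vinylogous carboxylate (dienolate) of 15 with MeI in a protic medium, as in the C-methylation of phloroglucinol-derived enolates, which stops once C4 is quaternary; C6 is set by the choice of flank, because the ring A face turned toward C10 is covered by the CMe2 bridge (C6 is syn to C16) and on the open face the C7 isopropyl group lies over C1/C2 while only C7–H lies over C5/C4, so MeI should enter at C4 and leave the C5 carbonyl trans to isopropyl as in the target.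

**Compound list**
1 | (1R,5R)-(+)-β-pinene | C=C1CC[C@@H]2C[C@H]1C2(C)C | starting material
2 | (1S,5R)-(−)-nopinone (6,6-dimethylbicyclo[3.1.1]heptan-2-one) | O=C1CC[C@@H]2C[C@H]1C2(C)C | intermediate
3 | dibenzyl malonate | O=C(CC(=O)OCc1ccccc1)OCc1ccccc1 | starting material
4 | dibenzyl 2-[(1S,5R)-6,6-dimethylbicyclo[3.1.1]heptan-2-ylidene]malonate (nopinylidenemalonate) | O=C(OCc1ccccc1)C(C(=O)OCc1ccccc1)=C1CC[C@@H]2C[C@H]1C2(C)C | intermediate
5 | 5-bromo-2-methylpent-2-ene | CC(C)=CCCBr | starting material
6 | (4-methylpent-3-en-1-yl)magnesium bromide (homoprenylmagnesium bromide) | CC(C)=CCC[Mg]Br | intermediate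
7 | dibenzyl 2-[6,6-dimethyl-2-(4-methylpent-3-en-1-yl)bicyclo[3.1.1]heptan-2-yl]malonate; at C10 the homoprenyl chain is anti and the malonyl carbon syn to the CMe2 bridge | O=C(OCc1ccccc1)C(C(=O)OCc1ccccc1)[C@@]1(CCC=C(C)C)CC[C@@H]2C[C@H]1C2(C)C | intermediate
8 | dibenzyl 6,6-dimethyl-3'-(prop-1-en-2-yl)spiro[bicyclo[3.1.1]heptane-2,1'-cyclopentane]-2',2'-dicarboxylate; isopropenyl at C7 cis to C11, C6 syn to the CMe2 bridge | O=C(OCc1ccccc1)C1(C(=O)OCc2ccccc2)[C@@H](C(C)=C)CC[C@@]13CC[C@@H]4C[C@H]3C4(C)C | intermediate
9 | 6,6-dimethyl-3'-isopropylspiro[bicyclo[3.1.1]heptane-2,1'-cyclopentane]-2',2'-dicarboxylic acid; same configuration as 8 | OC(=O)C1(C(=O)O)[C@@H](C(C)C)CC[C@@]12CC[C@@H]3C[C@H]2C3(C)C | intermediate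
10 | 6,6-dimethyl-3'-isopropylspiro[bicyclo[3.1.1]heptane-2,1'-cyclopentane]-2',2'-dicarbonyl dichloride | ClC(=O)C1(C(=O)Cl)[C@@H](C(C)C)CC[C@@]12CC[C@@H]3C[C@H]2C3(C)C | intermediate
11 | 3-pentanone | CCC(=O)CC | starting material
12 | (Z)-3-(trimethylsilyloxy)pent-2-ene | C/C=C(/CC)O[Si](C)(C)C | intermediate
13 | β-diketone acid chloride: C6 carries one COCl and one 2-methyl-1,3-dioxopentyl arm (mixture at C2 and C6, all isomers converge on 14) | CCC(=O)C(C)C(=O)C1(C(Cl)=O)[C@@H](C(C)C)CC[C@@]12CC[C@@H]3C[C@H]2C3(C)C | intermediate
14 | symmetric spiro trione: ring A 2,4-dimethylcyclohexane-1,3,5-trione on spiro C6, drawn as a dienol; C6 without fixed configuration | OC1=C(C)C(=O)C2(C(O)=C1C)[C@@H](C(C)C)CC[C@@]21CC[C@@H]2C[C@H]1C2(C)C | intermediate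
15 | 3-O-methyl ether of 14 (5-hydroxy-3-methoxy-2,4-dimethylcyclohexa-2,4-dien-1-one ring A on spiro C6); C6 without fixed configuration | COC1=C(C)C(=O)C2(C(O)=C1C)[C@@H](C(C)C)CC[C@@]21CC[C@@H]2C[C@H]1C2(C)C | intermediate
16 | CNP0307059.1: ring A 3-methoxy-2,4,4-trimethylcyclohex-2-ene-1,5-dione spiro at C6; C1 carbonyl cis and C5 carbonyl trans to the C7 isopropyl group; isopropyl cis to C11; C6 syn to the CMe2 bridge | COC1=C(C)C(=O)[C@@]2(C(=O)C1(C)C)[C@@H](C(C)C)CC[C@@]21CC[C@@H]2C[C@H]1C2(C)C | target

**Count**
Total steps: 10. Longest linear sequence: 9 (steps 1–6 and 8–10 from β-pinene); step 7 is a one-step side branch.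

**Steps most likely to fail**

1. Step 8. The intermolecular acylation at a doubly neopentylic acyl chloride may be slow, and the ring may then close through the enol oxygen O3 instead of through C4. Fallback, setting out from 10 and 12 and coming back at 14: the closure through oxygen is used on purpose. With TiCl4 alone and no amine at rt, 13 should cyclise to the spiro 6-ethyl-5-methyl-2H-pyran-2,4(3H)-dione enol lactone F1. NaOMe in MeOH then opens the lactone to the methyl 3,5-dioxo ester F2, which is not isolated. After exchange of the solvent for THF, KOtBu closes C4 onto the ester (Dieckmann condensation, the enol-lactone-to-1,3-dione rearrangement) and gives 14.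

2. Step 10. MeI may discriminate poorly between the C2 and C4 flanks of the dienolate, and methylation at O1 or O5 may compete. Fallback, setting out from 15 and coming back at 16: the carbon is delivered from oxygen instead of from solution. Me2S and N-chlorosuccinimide in CH2Cl2 at −25 °C, then Et3N (Gassman ortho-alkylation, which with 2,6-disubstituted phenols gives 6-(methylthiomethyl)cyclohexadienones) should form the oxysulfonium ylide at the less hindered oxygen O5, next to C7–H and not to the isopropyl group. Its [2,3]-sigmatropic shift places CH2SMe on the adjacent C4 and gives the 4-(methylthiomethyl) dienone F3, as a mixture at C4 that does not matter. Raney Ni in EtOH cleaves the C–S bonds and gives 16.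

3. Step 4. Oxidative enolisation of the hindered malonate may be slow, and the tertiary radical may end as a lactone with the cis ester or as the C7=CMe2 alkene, which would erase the C7 stereocentre. Fallback, setting out from 7 and coming back at 9: NaH and then N-bromosuccinimide in THF give the bromomalonate F4. Bu3SnH and AIBN in benzene at 80 °C generate the same C6 radical, which closes 5-exo and is reduced at the tertiary carbon to the isopropyl diester F5 (reductive instead of oxidative termination). Hydrogenolysis with H2 and Pd/C gives 9.

**Further compounds**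
F1 | step 8 | spiro enol lactone: 6-ethyl-5-methyl-2H-pyran-2,4(3H)-dione with C3 of the pyran as spiro C6 (mixture at C6) | CCC1=C(C)C(=O)C2(C(=O)O1)[C@@H](C(C)C)CC[C@@]21CC[C@@H]2C[C@H]1C2(C)C
F2 | step 8 | methyl 3,5-dioxo ester: C6 carries CO2Me and the 2-methyl-1,3-dioxopentyl arm (mixture at C2 and C6) | CCC(=O)C(C)C(=O)C1(C(=O)OC)[C@@H](C(C)C)CC[C@@]12CC[C@@H]3C[C@H]2C3(C)C
F3 | step 10 | 4-(methylthiomethyl) analogue of 16 (mixture at C4) | COC1=C(C)C(=O)[C@@]2(C(=O)C1(C)CSC)[C@@H](C(C)C)CC[C@@]21CC[C@@H]2C[C@H]1C2(C)C
F4 | step 4 | dibenzyl 2-bromo-2-[6,6-dimethyl-2-(4-methylpent-3-en-1-yl)bicyclo[3.1.1]heptan-2-yl]malonate | O=C(OCc1ccccc1)C(Br)(C(=O)OCc1ccccc1)[C@@]1(CCC=C(C)C)CC[C@@H]2C[C@H]1C2(C)C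
F5 | step 4 | dibenzyl 6,6-dimethyl-3'-isopropylspiro[bicyclo[3.1.1]heptane-2,1'-cyclopentane]-2',2'-dicarboxylate | O=C(OCc1ccccc1)C1(C(=O)OCc2ccccc2)[C@@H](C(C)C)CC[C@@]13CC[C@@H]4C[C@H]3C4(C)C
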